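**Plan**
- Retrosynthesis: remove the C15 methylene and the C7 acetate, open the 1,2-dioxane at O–C11 (SN2) and O–C8 (O2 capture), then cut C5–C6 of the 14-membered ring; the open chain is cut further at C8=C9, C11–C12, C2–C3 and C1–C14.
- Enabling feature: the E-trisubstituted C3=C4 alkene lies between the lactone carbinol C2 and the C5–C6 ethylene that leads to oxygenated C7. A C6 carbene next to a C7 ketone and a phenylthio group on C3 of a C4=C5 isopropenyl unit are therefore related to it by a [2,3] shift of a sulfonium ylide.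
- Forward: C1–C14 (Evans alkylation), C2–C3 with closure of the γ-lactone, C11–C12 (Nozaki–Hiyama–Kishi), C8=C9 (Wittig), diazo transfer; the 14-membered carbocycle closes in step 17, the 1,2-dioxane in step 21, the exocyclic methylene comes last.
- Stereocentres: C1 from the (S)-benzyloxazolidinone; C2 from the isopinocampheylborane reagent (C3 is carried as a mixture because it becomes sp2); C11 from a CBS reduction, set epimeric and inverted in the peroxide SN2; C8 from face-selective O2 capture in the macrocycle; C7 from Felkin–Anh hydride addition.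
- Alkenes: 12Z from Red-Al/I2 on but-2-yn-1-ol; 3E from the envelope transition state of the [2,3] shift.

Key step: step 17

Remark: cembrane numbering is used from compound 18 on (C1 = lactone CH bearing the CH2 arm C14, C2 = lactone O–CH, C15/C16 = lactone CH2/C=O); C3 of the sulfide is left undefined in names and SMILES up to compound 31.
Remark: 3-[(tert-butyldimethylsilyl)oxy]propanal and 3-(triphenylphosphoranylidene)butan-2-one are taken as purchasable.

Step 1
Reactants: 1 but-2-yn-1-ol
Product: 3 (Z)-3-iodobut-2-en-1-ol, via sodium alkenylalanate 2 (not isolated)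
Conditions: NaAlH2(OCH2CH2OMe)2, THF, 0 → 25 °C; then I2, −78 → 0 °C
Reagents that add atoms: iodine, II
Why: Hydroxyl-directed trans-hydroalumination places hydride on C2 and aluminium on C3 through a five-membered alanate, and iodinolysis with retention should give the Z-iodoalkene that becomes the 12Z double bond.

Step 2
Reactants: 3 (Z)-3-iodobut-2-en-1-ol
Product: 4 (Z)-1-bromo-3-iodobut-2-ene
Conditions: CBr4, PPh3, CH2Cl2, 0 °C
Reagents that add atoms: carbon tetrabromide, BrC(Br)(Br)Br
Why: Appel bromination is an SN2 displacement at the primary allylic carbon and leaves the alkene geometry untouched.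

Step 3
Reactants: 5 4-(tert-butoxy)-4-oxobutanoic acid; 6 (S)-4-benzyl-1,3-oxazolidin-2-one
Product: 8 tert-butyl 4-[(4S)-4-benzyl-2-oxo-1,3-oxazolidin-3-yl]-4-oxobutanoate, via mixed pivalic anhydride 7 (not isolated)
Conditions: t-BuCOCl, Et3N, THF, −20 °C; then 6, LiCl, 25 °C
Reagents that add atoms: none
Why: N-Acylation of the oxazolidinone through the mixed anhydride, which is attacked at the less hindered succinyl carbonyl, is a standard way to Evans imides.

Step 4
Reactants: 8 tert-butyl 4-[(4S)-4-benzyl-2-oxo-1,3-oxazolidin-3-yl]-4-oxobutanoate; 4 (Z)-1-bromo-3-iodobut-2-ene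
Product: 10 tert-butyl (3S,5Z)-3-{[(4S)-4-benzyl-2-oxo-1,3-oxazolidin-3-yl]carbonyl}-6-iodohept-5-enoate, via sodium enolate 9 (not isolated)
Conditions: NaN(SiMe3)2, THF, −78 °C; then 4, −78 → −40 °C
Reagents that add atoms: none
Why: Evans asymmetric alkylation: the imide α-CH2 is more acidic than the ester α-CH2, and the chelated Z-enolate is alkylated on the face opposite the benzyl group, which sets C1 as (S).

Step 5
Reactants: 10 tert-butyl (3S,5Z)-3-{[(4S)-4-benzyl-2-oxo-1,3-oxazolidin-3-yl]carbonyl}-6-iodohept-5-enoate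
Product: 11 tert-butyl (3S,5Z)-3-(hydroxymethyl)-6-iodohept-5-enoate
Conditions: LiBH4, H2O (1 equiv), Et2O, 0 °C
Reagents that add atoms: none
Why: Reductive cleavage of the auxiliary with LiBH4 attacks the lithium-chelated imide carbonyl and should spare the tert-butyl ester and the iodoalkene.

Step 6
Reactants: 11 tert-butyl (3S,5Z)-3-(hydroxymethyl)-6-iodohept-5-enoate
Product: 12 tert-butyl (3S,5Z)-3-formyl-6-iodohept-5-enoate
Conditions: Dess–Martin periodinane, CH2Cl2, 0 → 25 °C; used at once
Reagents that add atoms: none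
Why: Dess–Martin oxidation is near-neutral, so the α-stereocentre C1 of the aldehyde should not epimerise.

Step 7
Reactants: 13 thiophenol; 14 3-chloro-2-methylprop-1-ene
Product: 15 (2-methylprop-2-en-1-yl)(phenyl)sulfane
Conditions: NaOH, EtOH, 0 → 25 °C
Reagents that add atoms: none
Why: SN2 alkylation of the thiolate by the primary allylic chloride.

Step 8
Reactants: 15 (2-methylprop-2-en-1-yl)(phenyl)sulfane; 12 tert-butyl (3S,5Z)-3-formyl-6-iodohept-5-enoate
Product: 19 (4S,5R)-4-[(2Z)-3-iodobut-2-en-1-yl]-5-[2-methyl-1-(phenylsulfanyl)prop-2-en-1-yl]oxolan-2-one, via lithiated sulfide 16 (not isolated), via allylborane 17 (not isolated), via hydroxy ester 18 (not isolated)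
Conditions: 15, n-BuLi, THF, −78 → −20 °C; (−)-Ipc2BOMe, −78 °C; BF3·OEt2; 12, −78 °C; HOCH2CH2NH2; then p-TsOH (cat.), CH2Cl2, 25 °C
Reagents that add atoms: none
Why: Proposed new method: lithiation of 15 at the sulfur-bearing allylic carbon and boration at the unsubstituted terminus should give a γ-(phenylthio)methallyl diisopinocampheylborane, which adds to the aldehyde through a closed six-membered chair with allylic transposition, so that C3 carries sulfur and the C4=C5 isopropenyl group, while the isopinocampheyl groups derived from (+)-α-pinene direct attack to the Si face and set C2 as (R) against the negligible bias of C1 and whatever the reagent geometry (both C3 epimers are usable); the closest known reactions are the γ-alkoxyallylboration of aldehydes with diisopinocampheylboranes and the α-selective addition of boron and titanium ate complexes of lithiated allyl sulfides to aldehydes; acid then closes the cis γ-lactone by transesterification of the tert-butyl ester.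

Step 9
Reactants: 19 (4S,5R)-4-[(2Z)-3-iodobut-2-en-1-yl]-5-[2-methyl-1-(phenylsulfanyl)prop-2-en-1-yl]oxolan-2-one; 20 3-[(tert-butyldimethylsilyl)oxy]propanal
Product: 21 C11 allylic alcohols (both epimers): lactone 19 in which iodine on C12 is replaced by CH(OH)CH2CH2OSi(t-Bu)Me2
Conditions: CrCl2, NiCl2 (cat.), DMF, 25 °C
Reagents that add atoms: none
Why: Nozaki–Hiyama–Kishi coupling: zerovalent nickel inserts into the C–I bond, transmetalation gives an alkenylchromium that adds to the aldehyde but not to the lactone, with retention of the Z geometry; C11 is not controlled here and is corrected in steps 10 and 11.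

Step 10
Reactants: 21 C11 allylic alcohols
Product: 22 Z-enone (C11 ketone)
Conditions: MnO2, CH2Cl2, 25 °C
Reagents that add atoms: none
Why: MnO2 oxidises only the allylic alcohol and leaves the aryl sulfide alone.

Step 11
Reactants: 22 Z-enone (C11 ketone)
Product: 23 (11S)-allylic alcohol
Conditions: (R)-B-methyl oxazaborolidine from diphenylprolinol (CBS catalyst, 0.3 equiv), catecholborane, toluene, −78 °C
Reagents that add atoms: none
Why: Corey–Bakshi–Shibata reduction with the α-methyl alkenyl group as the large substituent should deliver hydride under catalyst control to give (11S), the epimer needed for the later inversion.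

Step 12
Reactants: 23 (11S)-allylic alcohol
Product: 24 C9,C11 bis(tert-butyldimethylsilyl) ether
Conditions: t-BuMe2SiOTf, 2,6-lutidine, CH2Cl2, −78 → 0 °C
Reagents that add atoms: tert-butyldimethylsilyl triflate, CC(C)(C)[Si](C)(C)OS(=O)(=O)C(F)(F)F
Why: Silylation of the secondary allylic alcohol under non-nucleophilic base, needed because a free hydroxyl would intercept the carbene in step 17.

Step 13
Reactants: 24 C9,C11 bis(tert-butyldimethylsilyl) ether
Product: 25 C9 primary alcohol (C11 silyl ether kept)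
Conditions: HF·pyridine, pyridine, THF, 0 °C
Reagents that add atoms: none
Why: Buffered HF cleaves the unhindered primary silyl ether much faster than the secondary allylic one (steric selection).

Step 14
Reactants: 25 C9 primary alcohol
Product: 26 C9 aldehyde (β-silyloxy aldehyde)
Conditions: SO3·pyridine, DMSO, i-Pr2NEt, CH2Cl2, 0 °C
Reagents that add atoms: none
Why: Parikh–Doering oxidation is mild enough to spare the sulfide and to avoid β-elimination of the silyloxy group.

Step 15
Reactants: 26 C9 aldehyde; 27 3-(triphenylphosphoranylidene)butan-2-one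
Product: 28 (8E)-methyl enone (C6 methyl, C7 ketone)
Conditions: toluene, 90 °C
Reagents that add atoms: none
Why: Wittig olefination with a stabilised α-branched ylide gives the E-trisubstituted enone under neutral conditions.

Step 16
Reactants: 28 (8E)-methyl enone
Product: 31 α-diazo enone (C6 diazo, C7 ketone), via lithium enolate 29 (not isolated), via trifluoroacetyl ketone 30 (not isolated)
Conditions: LiN(SiMe3)2, THF, −78 °C; CF3CO2CH2CF3; aq. HCl; then MeSO2N3, Et3N, H2O, MeCN, 25 °C
Reagents that add atoms: methanesulfonyl azide, CS(=O)(=O)N=[N+]=[N-]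
Why: Detrifluoroacetylative diazo transfer: kinetic deprotonation of the α′-methyl group (faster than lactone enolisation), trifluoroacetylation, diazo transfer to the activated methylene and loss of the trifluoroacetyl group give the diazo ketone without exposing the enone to diazomethane.

Step 17
Reactants: 31 α-diazo enone
Product: 33 14-membered enone with E C3=C4 alkene and exocyclic phenylthio group on C6, via cyclic sulfonium ylide 32 (not isolated)
Conditions: Rh2(OAc)4 (3 mol %), CH2Cl2, 40 °C, syringe-pump addition of 31 over 12 h, final 1 mM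
Reagents that add atoms: none
Why: Proposed new method: Rh2(OAc)4 decomposes the diazo ketone to an electrophilic C6 rhodium carbene, which the C3 phenylthio group should capture faster than any alkene or C–H bond to give the 13-membered cyclic sulfonium ylide 32, stabilised by the C7 carbonyl. A concerted five-centre [2,3]-sigmatropic shift then joins C6 to the isopropenyl terminus C5, breaks the C3–S bond and moves the double bond to C3=C4, so the 14-membered carbocycle arises by ylide formation across the chain ends followed by ring expansion, with sulfur left outside the ring on C6. The closest known reactions are the intermolecular Doyle–Kirmse reaction of allyl sulfides with diazo ketones and macrocyclisations through metal-carbene oxonium-ylide formation and [2,3] shift; closing a ring of this size through a sulfonium ylide is the untested element. No stereocentre of consequence is created: both C3 epimers of 31 converge and the C6 epimers of 33 are erased in step 18. The E geometry of C3=C4 should follow from the envelope transition state with the C2 substituent pseudo-equatorial. Sulfur capture over cyclopropanation, carbene dimerisation and intermolecular ylide formation is secured by the nucleophilic aryl sulfide, slow addition and high dilution.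

Step 18
Reactants: 33 14-membered enone with C6 phenylthio group
Product: 34 macrocyclic enone with C6 methylene (C11 silyl ether)
Conditions: SmI2 (2.1 equiv), THF/MeOH, −78 °C
Reagents that add atoms: none
Why: Reductive cleavage of an α-phenylthio ketone: the ketyl expels thiolate, and the samarium enolate is protonated at C6 faster than the enone is reduced at −78 °C.

Step 19
Reactants: 34 macrocyclic enone (C11 silyl ether)
Product: 35 (11S)-alcohol
Conditions: HF·pyridine, THF, 0 → 25 °C
Reagents that add atoms: none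
Why: Fluoride-mediated desilylation; enone and lactone tolerate the mildly acidic medium.

Step 20
Reactants: 35 (11S)-alcohol
Product: 36 (11S)-mesylate
Conditions: MeSO2Cl, Et3N, CH2Cl2, −40 °C; cold work-up, used at once
Reagents that add atoms: methanesulfonyl chloride, CS(=O)(=O)Cl
Why: Sulfonylation through the sulfene occurs at oxygen with retention at C11; the allylic mesylate is kept cold and carried on directly.

Step 21
Reactants: 36 (11S)-mesylate
Product: 38 peroxy ketone with the C8–O–O–C11 1,2-dioxane (8S,11R), via C8 hydroperoxide 37 (not isolated)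
Conditions: Mn(dpm)3 (5 mol %), PhSiH3, O2 (1 atm), CH2Cl2/i-PrOH 9:1, −10 °C; then Et3N, 0 °C
Reagents that add atoms: dioxygen, O=O
Why: Mukaiyama-type hydroperoxidation: hydrogen-atom transfer from the manganese hydride to C9 of the enone (preferred over the isolated alkenes because it gives a stabilised tertiary α-keto radical) and O2 capture at C8, expected on the outer face of the macrocycle, give the hydroperoxide, which then closes the dioxane by 6-exo-tet SN2 on the allylic mesylate with inversion to (11R).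

Step 22
Reactants: 38 peroxy ketone
Product: 39 (7S)-alcohol
Conditions: NaBH4, MeOH, −40 °C
Reagents that add atoms: none
Why: Polar Felkin–Anh addition: hydride attacks anti to the C8–O bond and past the C8 methyl group, which should give the 7,8-syn alcohol (7S); the dialkyl peroxide and the lactone are inert to borohydride at this temperature.

Step 23
Reactants: 39 (7S)-alcohol
Product: 40 C7 acetate
Conditions: Ac2O, pyridine, DMAP (cat.), CH2Cl2, 0 °C
Reagents that add atoms: acetic anhydride, CC(=O)OC(C)=O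
Why: Standard nucleophile-catalysed acetylation of the secondary alcohol.

Step 24
Reactants: 40 C7 acetate
Product: 44 target (CNP0238885.10), via lithium lactone enolate 41 (not isolated), via Mannich base 42 (not isolated), via trimethylammonium iodide 43 (not isolated)
Conditions: LiN(SiMe3)2 (1.05 equiv), THF, −78 °C; CH2=NMe2 I (Eschenmoser's salt), −78 → 0 °C; then MeI, MeOH, 25 °C; then NaHCO3 (aq), CH2Cl2
Reagents that add atoms: dimethyl(methylidene)ammonium iodide, C=[N+](C)C.[I-]
Why: Eschenmoser methylenation: the γ-lactone α-CH2 is more acidic than the acetate, its enolate undergoes a Mannich reaction, and quaternisation followed by E1cB elimination under bicarbonate gives the exocyclic methylene without strong base in contact with the peroxide at the end.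

**Compound list**
1 | but-2-yn-1-ol | CC#CCO | starting material
2 | cyclic sodium alkenylalanate from hydroalumination of 1 | CC1=CCO[Al-]1(OCCOC)OCCOC.[Na+] | intermediate
3 | (Z)-3-iodobut-2-en-1-ol | C/C(I)=C/CO | intermediate
4 | (Z)-1-bromo-3-iodobut-2-ene | C/C(I)=C/CBr | intermediate
5 | 4-(tert-butoxy)-4-oxobutanoic acid | CC(C)(C)OC(=O)CCC(=O)O | starting material
6 | (S)-4-benzyl-1,3-oxazolidin-2-one | O=C1OC[C@H](Cc2ccccc2)N1 | starting material
7 | 4-(tert-butoxy)-4-oxobutanoic pivalic anhydride | CC(C)(C)OC(=O)CCC(=O)OC(=O)C(C)(C)C | intermediate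
8 | tert-butyl 4-[(4S)-4-benzyl-2-oxo-1,3-oxazolidin-3-yl]-4-oxobutanoate | CC(C)(C)OC(=O)CCC(=O)N1[C@@H](Cc2ccccc2)COC1=O | intermediate
9 | sodium (Z)-enolate of 8 | CC(C)(C)OC(=O)C/C=C(\[O-])N1[C@@H](Cc2ccccc2)COC1=O.[Na+] | intermediate
10 | tert-butyl (3S,5Z)-3-{[(4S)-4-benzyl-2-oxo-1,3-oxazolidin-3-yl]carbonyl}-6-iodohept-5-enoate | CC(C)(C)OC(=O)C[C@H](C/C=C(/C)I)C(=O)N1[C@@H](Cc2ccccc2)COC1=O | intermediate
11 | tert-butyl (3S,5Z)-3-(hydroxymethyl)-6-iodohept-5-enoate | CC(C)(C)OC(=O)C[C@H](C/C=C(/C)I)CO | intermediate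
12 | tert-butyl (3S,5Z)-3-formyl-6-iodohept-5-enoate | CC(C)(C)OC(=O)C[C@H](C/C=C(/C)I)C=O | intermediate
13 | thiophenol | Sc1ccccc1 | starting material
14 | 3-chloro-2-methylprop-1-ene | CC(=C)CCl | starting material
15 | (2-methylprop-2-en-1-yl)(phenyl)sulfane | CC(=C)CSc1ccccc1 | intermediate
16 | 1-lithio-2-methylallyl phenyl sulfide | [Li]C(Sc1ccccc1)C(C)=C | intermediate
17 | [2-methyl-3-(phenylsulfanyl)prop-2-en-1-yl]bis(isopinocampheyl)borane (isopinocampheyl from (+)-α-pinene; alkene geometry undefined) | CC(=CSc1ccccc1)CB([C@@H]1C[C@@H]2C[C@H]([C@H]1C)C2(C)C)[C@@H]1C[C@@H]2C[C@H]([C@H]1C)C2(C)C | intermediate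
18 | tert-butyl (3S,5Z)-3-[(1R)-1-hydroxy-3-methyl-2-(phenylsulfanyl)but-3-en-1-yl]-6-iodohept-5-enoate (C3 epimers) | CC(C)(C)OC(=O)C[C@H](C/C=C(/C)I)[C@@H](O)C(Sc1ccccc1)C(C)=C | intermediate
19 | (4S,5R)-4-[(2Z)-3-iodobut-2-en-1-yl]-5-[2-methyl-1-(phenylsulfanyl)prop-2-en-1-yl]oxolan-2-one | C/C(I)=C/C[C@H]1CC(=O)O[C@H]1C(Sc1ccccc1)C(C)=C | intermediate
20 | 3-[(tert-butyldimethylsilyl)oxy]propanal | O=CCCO[Si](C)(C)C(C)(C)C | starting material
21 | C11 allylic alcohols (both epimers), C9 silyl ether, 12Z | CC(C)(C)[Si](C)(C)OCCC(O)/C(C)=C\C[C@H]1CC(=O)O[C@H]1C(Sc1ccccc1)C(C)=C | intermediate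
22 | Z-enone (C11 ketone), C9 silyl ether | CC(C)(C)[Si](C)(C)OCCC(=O)/C(C)=C\C[C@H]1CC(=O)O[C@H]1C(Sc1ccccc1)C(C)=C | intermediate
23 | (11S)-allylic alcohol, C9 silyl ether | CC(C)(C)[Si](C)(C)OCC[C@H](O)/C(C)=C\C[C@H]1CC(=O)O[C@H]1C(Sc1ccccc1)C(C)=C | intermediate
24 | (11S)-C9,C11 bis(tert-butyldimethylsilyl) ether | CC(C)(C)[Si](C)(C)OCC[C@H](O[Si](C)(C)C(C)(C)C)/C(C)=C\C[C@H]1CC(=O)O[C@H]1C(Sc1ccccc1)C(C)=C | intermediate
25 | C9 primary alcohol, (11S)-silyl ether | OCC[C@H](O[Si](C)(C)C(C)(C)C)/C(C)=C\C[C@H]1CC(=O)O[C@H]1C(Sc1ccccc1)C(C)=C | intermediate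
26 | C9 aldehyde, (11S)-silyl ether | O=CC[C@H](O[Si](C)(C)C(C)(C)C)/C(C)=C\C[C@H]1CC(=O)O[C@H]1C(Sc1ccccc1)C(C)=C | intermediate
27 | 3-(triphenylphosphoranylidene)butan-2-one | CC(=O)C(C)=P(c1ccccc1)(c1ccccc1)c1ccccc1 | starting material
28 | (8E,12Z)-methyl enone, (11S)-silyl ether | CC(=O)/C(C)=C/C[C@H](O[Si](C)(C)C(C)(C)C)/C(C)=C\C[C@H]1CC(=O)O[C@H]1C(Sc1ccccc1)C(C)=C | intermediate
29 | lithium α′-enolate of 28 | [Li]OC(=C)/C(C)=C/C[C@H](O[Si](C)(C)C(C)(C)C)/C(C)=C\C[C@H]1CC(=O)O[C@H]1C(Sc1ccccc1)C(C)=C | intermediate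
30 | α′-trifluoroacetyl ketone of 28 | FC(F)(F)C(=O)CC(=O)/C(C)=C/C[C@H](O[Si](C)(C)C(C)(C)C)/C(C)=C\C[C@H]1CC(=O)O[C@H]1C(Sc1ccccc1)C(C)=C | intermediate
31 | open-chain α-diazo enone (C6 diazo, C7 ketone, (11S)-silyl ether, cis lactone, C3 phenylthio isopropenyl unit) | [N-]=[N+]=CC(=O)/C(C)=C/C[C@H](O[Si](C)(C)C(C)(C)C)/C(C)=C\C[C@H]1CC(=O)O[C@H]1C(Sc1ccccc1)C(C)=C | intermediate
32 | 13-membered cyclic sulfonium ylide (S bonded to C3 and C6) | [CH-]1C(=O)/C(C)=C/C[C@H](O[Si](C)(C)C(C)(C)C)/C(C)=C\C[C@H]2CC(=O)O[C@H]2C(C(C)=C)[S+]1c1ccccc1 | intermediate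
33 | 14-membered (3E,8E,12Z)-enone, C6 phenylthio (both epimers), (11S)-silyl ether | C1C(=O)O[C@H]2/C=C(\C)CC(Sc3ccccc3)C(=O)/C(C)=C/C[C@H](O[Si](C)(C)C(C)(C)C)/C(C)=C\C[C@@H]12 | intermediate
34 | macrocyclic enone, C6 methylene, (11S)-silyl ether | C1C(=O)O[C@H]2/C=C(\C)CCC(=O)/C(C)=C/C[C@H](O[Si](C)(C)C(C)(C)C)/C(C)=C\C[C@@H]12 | intermediate
35 | macrocyclic enone, (11S)-alcohol | C1C(=O)O[C@H]2/C=C(\C)CCC(=O)/C(C)=C/C[C@H](O)/C(C)=C\C[C@@H]12 | intermediate
36 | macrocyclic enone, (11S)-mesylate | C1C(=O)O[C@H]2/C=C(\C)CCC(=O)/C(C)=C/C[C@H](OS(C)(=O)=O)/C(C)=C\C[C@@H]12 | intermediate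
37 | (8S)-hydroperoxy ketone, (11S)-mesylate | C1C(=O)O[C@H]2/C=C(\C)CCC(=O)[C@@](C)(OO)CC[C@H](OS(C)(=O)=O)/C(C)=C\C[C@@H]12 | intermediate
38 | (8S,11R)-peroxy-bridged C7 ketone | C1C(=O)O[C@H]2/C=C(\C)CCC(=O)[C@]3(C)CC[C@@H](OO3)/C(C)=C\C[C@@H]12 | intermediate
39 | (7S,8S,11R)-alcohol | C1C(=O)O[C@H]2/C=C(\C)CC[C@H](O)[C@]3(C)CC[C@@H](OO3)/C(C)=C\C[C@@H]12 | intermediate
40 | (7S,8S,11R)-acetate | C1C(=O)O[C@H]2/C=C(\C)CC[C@H](OC(C)=O)[C@]3(C)CC[C@@H](OO3)/C(C)=C\C[C@@H]12 | intermediate
41 | lithium enolate of lactone 40 | C1=C(O[Li])O[C@H]2/C=C(\C)CC[C@H](OC(C)=O)[C@]3(C)CC[C@@H](OO3)/C(C)=C\C[C@@H]12 | intermediate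
42 | α-(dimethylaminomethyl) lactone (C15 epimers) | CN(C)CC1C(=O)O[C@H]2/C=C(\C)CC[C@H](OC(C)=O)[C@]3(C)CC[C@@H](OO3)/C(C)=C\C[C@@H]12 | intermediate
43 | α-(trimethylammoniomethyl) lactone iodide | C[N+](C)(C)CC1C(=O)O[C@H]2/C=C(\C)CC[C@H](OC(C)=O)[C@]3(C)CC[C@@H](OO3)/C(C)=C\C[C@@H]12.[I-] | intermediate
44 | CNP0238885.10, (1S,2S,7S,8S,11R,3E,12Z) | C=C1C(=O)O[C@H]2/C=C(\C)CC[C@H](OC(C)=O)[C@]3(C)CC[C@@H](OO3)/C(C)=C\C[C@@H]12 | target

**Step count**
Total: 24 steps. Longest linear sequence: 22 steps (from but-2-yn-1-ol: steps 1, 2, 4–6, 8–24).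

**Steps most likely to fail**

1. Step 17. The carbene may dimerise, form ylides between molecules, add to the 12Z alkene, or the sulfide may slow the catalyst by binding to rhodium, so that the ring does not close. Fallback: the route leaves at aldehyde 26. An intermolecular Doyle–Kirmse reaction of 26 with diethyl (4-diazo-3-oxobutan-2-yl)phosphonate F1 (from commercial diethyl (3-oxobutan-2-yl)phosphonate by detrifluoroacetylative diazo transfer) and Rh2(OAc)4 would form the C5–C6 bond and the E C3=C4 alkene in the open chain, giving the keto phosphonate aldehyde F2. An intramolecular Horner–Wadsworth–Emmons olefination under Masamune–Roush conditions (LiCl, i-Pr2NEt, MeCN, high dilution) would then close the 14-membered ring at C8=C9 and return to 33.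

2. Step 8. The borane may form or react with the wrong regiochemistry (bond formation at the unsubstituted allyl terminus, 1,3-boron shift), or facial control at C2 may be insufficient. Fallback: the route leaves at aldehyde 12. An Evans syn-aldol reaction (Bu2BOTf, i-Pr2NEt, non-oxidative work-up) with (S)-4-benzyl-3-[(phenylsulfanyl)acetyl]-1,3-oxazolidin-2-one F3 (from 6 and (phenylsulfanyl)acetyl chloride) would set C2 under auxiliary control and give the aldol adduct F4. Transamination with AlMe3/MeNH(OMe)·HCl would give the Weinreb amide F5, MeMgBr the methyl ketone F6, and methylenation with Cp2Ti(μ-Cl)(μ-CH2)AlMe2 would return to hydroxy ester 18 as a single C3 epimer, which is lactonised with acid as in step 8.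

3. Step 21. The allylic mesylate may ionise or solvolyse before the hydroperoxide is in place, O2 capture at C8 may be unselective, or base may cleave the α-hydroperoxy ketone. Fallback: the route leaves at silyl ether 34. Hydroperoxidation (Mn(dpm)3, PhSiH3, O2) with the C11 silyl ether still on would give the hydroperoxide F7, which is masked with 2-methoxypropene/PPTS as the peroxyketal F8; the C8 epimers can be separated at this stage. Bu4NF would free the C11 alcohol F9 and MsCl/Et3N would give the mesylate F10. AcOH/H2O/THF followed by Et3N would then unmask the hydroperoxide and close the dioxane, returning to 38.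

**Further compounds**
F1 | step 17 | diethyl (4-diazo-3-oxobutan-2-yl)phosphonate | CCOP(=O)(OCC)C(C)C(=O)C=[N+]=[N-]
F2 | step 17 | open-chain C9 aldehyde with C6 phenylthio, C7 ketone and C8 diethyl phosphonate, E C3=C4 | O=CC[C@H](O[Si](C)(C)C(C)(C)C)/C(C)=C\C[C@H]1CC(=O)O[C@H]1/C=C(\C)CC(Sc1ccccc1)C(=O)C(C)P(=O)(OCC)OCC
F3 | step 8 | (S)-4-benzyl-3-[(phenylsulfanyl)acetyl]-1,3-oxazolidin-2-one | O=C(CSc1ccccc1)N1[C@@H](Cc2ccccc2)COC1=O
F4 | step 8 | syn-aldol adduct of 12 and F3 | CC(C)(C)OC(=O)C[C@H](C/C=C(/C)I)[C@@H](O)[C@H](Sc1ccccc1)C(=O)N1[C@@H](Cc2ccccc2)COC1=O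
F5 | step 8 | Weinreb amide from F4 | CC(C)(C)OC(=O)C[C@H](C/C=C(/C)I)[C@@H](O)[C@H](Sc1ccccc1)C(=O)N(C)OC
F6 | step 8 | β-hydroxy α-phenylthio methyl ketone | CC(C)(C)OC(=O)C[C@H](C/C=C(/C)I)[C@@H](O)[C@H](Sc1ccccc1)C(C)=O
F7 | step 21 | (8S)-hydroperoxy ketone, (11S)-silyl ether | C1C(=O)O[C@H]2/C=C(\C)CCC(=O)[C@@](C)(OO)CC[C@H](O[Si](C)(C)C(C)(C)C)/C(C)=C\C[C@@H]12
F8 | step 21 | 2-methoxyprop-2-yl peroxyketal, (11S)-silyl ether | C1C(=O)O[C@H]2/C=C(\C)CCC(=O)[C@@](C)(OOC(C)(C)OC)CC[C@H](O[Si](C)(C)C(C)(C)C)/C(C)=C\C[C@@H]12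
F9 | step 21 | 2-methoxyprop-2-yl peroxyketal, (11S)-alcohol | C1C(=O)O[C@H]2/C=C(\C)CCC(=O)[C@@](C)(OOC(C)(C)OC)CC[C@H](O)/C(C)=C\C[C@@H]12
F10 | step 21 | 2-methoxyprop-2-yl peroxyketal, (11S)-mesylate | C1C(=O)O[C@H]2/C=C(\C)CCC(=O)[C@@](C)(OOC(C)(C)OC)CC[C@H](OS(C)(=O)=O)/C(C)=C\C[C@@H]12
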